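(The runs were computed on assumed constants, noise included.)

The vessel is closed, stirred and isothermal. Starting material meets 2.00 equiv of reagent for 4.0 h, and two earlier runs show what to watch.

| flask | starting material | reagent | remark | time |
|---|---|---|---|---|
| south | 28 mM | 2.8 equiv | run made earlier |  |
| north-east | 28 mM | 4.4 equiv | run made earlier |  |
| flask | 28 mM | 2.00 equiv |  | 4.0 h |

| run | time / h | first product / % | bis adduct / % | starting material / % |
|---|---|---|---|---|
| south | 0.200 | 40.3 | 4.0 | 54.6 |
| south | 0.417 | 55.6 | 10.2 | 31.5 |
| south | 1.00 | 61.4 | 28.9 | 7.6 |
| south | 2.50 | 52.4 | 46.2 | 1.9 |
| north-east | 0.200 | 52.3 | 8.7 | 38.6 |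
| north-east | 0.417 | 59.9 | 22.6 | 17.5 |
| north-east | 1.00 | 48.2 | 48.9 | 1.4 |
| north-east | 2.50 | 34.1 | 65.7 | 0.4 |

(scatter of a reading: 1 percentage point)



- equivalents of reagent to starting material, everything else as given, that leave most first product at 4.0 h
- the amount of first product then, in percent of the starting material charged
- the amount of first product with the amounts as given

Two readers of these runs disagree about why both slow down after the first hour. The forecast takes a ratio of the two rate constants near 0.27 and says “So activity or reagent is dying”. It gives 59.5% in the flask and 61% at 1.7 equiv.

My own view is that the second step also runs back. Once its forward and back rates are equal, dividing one by the other removes time and leaves the balance quotient Q = [bis adduct]/([first product][reagent]), an equilibrium constant, the mark of thermodynamic control. Counting the two products read, free reagent is the charge less one per first product and two per bis adduct. At 2.50 h the south run gives 23.3 /M and the north-east run 25.1 /M, although their reagent charges differ by a factor of 1.57. I carry the mean, Q = 24.2 /M, as a reading with its scatter, and a low one if the runs were still moving.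

Suppose the flask's starting material ends entirely as first product and bis adduct: at 2.00 equiv its free reagent then equals its first product, and Q gives 68.4% of first product. At the forecast's 1.7 equiv, the same reckoning gives 76.2%, more than the forecast's 61%, provided starting material is still consumed in time.

The flask gives 64.3%, within tolerance of the forecast and below my 68.4%, but the best is 73.0% at 1.33 equiv, 12 percentage points above the forecast.

    starting material + reagent → first product (k = 0.700 /M/min)
    reagent + first product ⇌ bis adduct (K = 27.0 /M, k = 0.230 /M/min)
    starting material + bis adduct → side product (k = 0.110 /M/min)

The forecast's picture of rates has its region early, when first product is made, each step taken net, 4.00 times faster than it is used up at 0.336 h, against 1.04 times at 4.00 h. In the flask at 4.00 h, Q times [reagent] gives 0.468 for [bis adduct]/[first product], and the flask holds 0.497. In a neighbour flask charged with 3.40 equiv of reagent, Q gives 1.24 for the same ratio at 4.00 h, and that flask holds 1.36.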